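## The problem

The target is a cis-fused 2,2a,7,7a-tetrahydro-1H-cyclobuta[a]indene in which ring A is the arene (C2b, C3 to C6, C6a), ring B the cyclopentane (closed by C2a, C7a and C7) and ring C the cyclobutane (completed by C1 and C2), with rings B and C sharing the C2a–C7a bond. C1 is CMe2, C2 carries the catechol ring, C3 the prenyl group, C4 a methoxy group, C6 a free hydroxyl, and C7 is CH2. Three contiguous stereocentres, C2 (S), C2a (R) and C7a (S), sit on ring C; the B/C fusion can only be cis, so C7a dictates C2a, and the catechol ring lies on the exo (convex) face, the face on which a reagent meets a trigonal C2, so that one stereocentre of defined absolute configuration can control the other two. Ring A needs its two oxygens told apart and a prenyl group placed at C3, between the methoxy group and the ring fusion. The free catechol oxidises easily, the prenyl alkene tolerates neither acid, electrophiles, hydrogenation nor a carbon radical close by, and a cationic centre at C7 or C2 invites ring expansion of the benzylic cyclobutane. Carbonyl-bearing intermediates can epimerise next to the carbonyl. The enabling feature is the unit C7a–C1(Me2)–C2 with C2a as a ring CH2, which is the cis-1,3-disubstituted 2,2-dimethylcyclobutane of the pinane terpenes. With a carbonyl at C7 linking C7a to ring A, the C2a–H cis to that carbonyl lies 1,5 to C2b and can be reached by a metal on C2b through a six-membered metallacycle.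

## Retrosynthesis

**21 ⇒ 20 (O–Si).** The catechol is unmasked last from bis-silyl ether 20. Fluoride is the only reagent class that frees it without acid or hydrogen near the prenyl group. The forward step only has to keep air away from the product.

**20 ⇒ 19 ⇒ 18 (C3–C1′ of the prenyl group, then C3–Br).** Cutting the prenyl group at its aryl bond leads to bromide 19 and from there to phenol 18. An earlier prenyl group would not survive the Lewis acid, hypohalite and C2 radical chemistry upstream. The forward bromination must go para to the C6 hydroxyl, and the coupling must deliver the linear allyl isomer.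

**18 ⇒ 16 ⇒ 15 (C7–H2 back to C7=O, O6–H back to O6–Me).** Retaining the C7 carbonyl in 15 is what makes the key step possible. The same carbonyl then distinguishes the two methoxy groups by chelation (15 → 16) and is finally removed through its neighbouring phenol via carbonate 17, without a cationic centre beside the cyclobutane. Placing these operations after the arylation keeps the phenol masked as its methyl ether through the organozinc chemistry.

**15 ⇒ 10 + 14 (C2–aryl).** The aryl group is cut off as arylzinc 14, made from bromide 12 and thus from catechol 11, leaving redox-active ester 10. The pinane pool supplies a carbon substituent at C2 on the endo face, not an aryl group. A decarboxylative radical arylation both swaps the substituent and moves it to the exo face. The forward reaction must capture a hindered cyclobutyl radical on its convex face.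

**10 ⇒ 9 ⇒ 8 (functional group changes).** The activated ester comes from acid 9 and this from methyl ester 8. The ester is the spectator form chosen for the key step.

**8 ⇒ 7 (C2b–C2a, ring B).** This cut removes ring B and the C2a stereocentre in one stroke. It leaves bromoketone 7, whose cyclobutane has only the two stereocentres already present in pinononic acid. The neighbouring cut at C7–C6a would demand a cyclobutane already arylated at C2a. A cut through ring C would discard the chiral-pool fragment. The forward reaction must activate one methylene C–H bond of the cyclobutane selectively without epimerising C7a.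

**7 ⇒ 6 ⇒ 5 (ester carbon from the acetyl group).** The ester of 7 comes from acid 6, obtained by haloform degradation of methyl ketone 5. The degradation has to come after the acylation. Performed on the keto acid itself it would give a meso diacid and erase the chirality.

**5 ⇒ 2 + 3 (C7–C6a).** Friedel–Crafts acylation of bromoarene 3 by the acid chloride 4 of acid 2 joins ring A to the cyclobutane. The arene is bought with its oxygen pattern and the bromine in place. The forward step needs attack ortho to bromine (para to one methoxy group), not between the methoxy groups.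

**2 ⇒ 1.** Oxidative cleavage of the enone of verbenone 1 gives acid 2, with all ring C carbons and the absolute configuration.

## Roads not taken

**Alternative 1:** Chiral keteniminium and indene crossed [2+2].
- **Cut:** C7a–C1 and C2a–C2, that is ring C.
- **Forward step:** The amide 2-{3,4-bis[(tert-butyldimethylsilyl)oxy]phenyl}-1-(trans-2,5-dimethylpyrrolidin-1-yl)ethan-1-one A2, with the auxiliary of the handedness that delivers A4, is activated with Tf2O and 2,4,6-collidine to its keteniminium triflate A3. Salt A3 adds across the C=C bond of 4-bromo-5-methoxy-7-[(triisopropylsilyl)oxy]-1H-indene A1, and aqueous hydrolysis gives the C1 cyclobutanone A4.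
- **Merits:** It is convergent, ring C and two bonds form at once, and the polarity matches (the iminium carbon goes to C7a and leaves a benzylic cation at C2a). In A4 the aryl group has arrived with the ring and the C3 bromine is present from the start. In convergence and in avoiding a late radical arylation and a late regioselective bromination this road is better.
- **Weak points:** In A4 the carbon C1 is a carbonyl. Turning a cyclobutanone flanked by two tertiary centres, one of them an epimerisable benzylic C2, into CMe2 is a multi-step and uncertain operation. The absolute configuration rests on auxiliary-controlled facial selectivity of an intermolecular cycloaddition whose sense and level are unknown for this pair, so the enantiomer of the auxiliary in A2 remains to be chosen. Indene A1 needs its own multi-step synthesis.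
- **Comparison:** The chosen plan sets against this a geminal dimethyl group and an absolute configuration that are bought, not made.

**Alternative 2:** Polyketide-type double Claisen and aldol folding.
- **Cut:** C7–C6a, C6a–C2b and C2b–C3, so that rings A and B are built on a finished cyclobutane.
- **Forward step:** Pentane-2,4-dione A6 is doubly deprotonated with lithium diisopropylamide and combined with dimethyl cis-3-[3,4-bis(methoxymethoxy)phenyl]-4,4-dimethylcyclobutane-1,2-dicarboxylate A5. Heating with NaOMe in methanol completes Claisen acylation, Dieckmann-type closure and aldol aromatisation to the 4,6-dihydroxy C7 ketone A7.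
- **Merits:** Two rings come from the cheap five-carbon unit A6 without a transition metal. In A7 the C6 hydroxyl is chelated to the ketone, so O4 can be methylated selectively without any demethylation. In step economy for the arene this road is better.
- **Weak points:** The two ester groups of A5 are different, and the first acylation must occur at the one on C7a, which is the more hindered (next to CMe2). Attack at the other ester gives the arene fused the wrong way round. Hot methoxide can epimerise the cis-diester. Diester A5 itself, with three stereocentres, still needs an enantioselective synthesis. The methoxymethyl groups must finally be removed with acid in the presence of the prenyl group.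
- **Comparison:** The chosen plan offers regiochemical certainty instead: ring A is bought intact and its two attachment points are fixed by the acylation and by the bromine.

**Alternative 3:** Danheiser benzannulation on a bicyclo[3.2.0]heptene.
- **Cut:** C2b–C3, C3–C4, C5–C6 and C6–C6a, that is ring A.
- **Forward step:** Irradiation of 2-diazo-1-{7-[3,4-bis(tert-butyldimethylsilyloxy)phenyl]-6,6-dimethylbicyclo[3.2.0]hept-2-en-2-yl}ethan-1-one A8 together with methoxyethyne A9 sets off Wolff rearrangement, ketene–alkyne [2+2] addition, four-electron ring opening and six-electron electrocyclisation. The product is the phenol A10.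
- **Merits:** Phenol A10 is the same compound as 18 of the chosen route. It arrives with the methoxy and hydroxyl groups already differentiated and C7 already CH2, so no demethylation or deoxygenation is needed and the regiochemistry is unambiguous. In the endgame this road is better.
- **Weak points:** Diazo ketone A8 contains the whole bicyclo[3.2.0]heptene with all three stereocentres and the aryl group. Its enantioselective construction is the real problem and the benzannulation does nothing for it. A diazo ketone on a strained alkene adds handling risk, and alkyne A9 is volatile and unstable.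
- **Comparison:** The chosen plan reaches the stereodefined cyclobutane in one step from a terpene and pays for it with three extra functional-group steps on ring A.

Key step: step 5

Assumption: commercial (1S,5S)-verbenone 1 is taken as enantiopure; if a lot is not, crystalline acid 2 is recrystallised, since every later stereocentre derives from it.

## Route

Step 1
Reactants: 1 (1S,5S)-(−)-verbenone
Product: 2 (1S,3R)-3-acetyl-2,2-dimethylcyclobutane-1-carboxylic acid (cis-pinononic acid)
Conditions: RuCl3·xH2O (2 mol%), NaIO4 (4.1 equiv), CCl4/MeCN/H2O, rt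
Reagents that add atoms: sodium periodate, [Na+].[O-]I(=O)(=O)=O (terminal oxidant, source of the new oxygen atoms through RuO4); water, O
Why: RuO4-catalysed oxidative cleavage of the enone C=C gives the methyl ketone and an α-keto acid, which is decarboxylated oxidatively to the acid. Neither ring stereocentre is touched, so the cis relation and the absolute configuration of the pinane ring are kept.

Step 2
Reactants: 2 cis-pinononic acid; 3 1-bromo-3,5-dimethoxybenzene
Product: 5 1-[(1R,3S)-3-(2-bromo-4,6-dimethoxybenzoyl)-2,2-dimethylcyclobutyl]ethan-1-one, via acid chloride 4 (not isolated)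
Conditions: (COCl)2, DMF (cat.), CH2Cl2, 0 °C to rt; then 3, AlCl3 (2.5 equiv), CH2Cl2, −20 to 0 °C
Reagents that add atoms: oxalyl chloride, ClC(=O)C(=O)Cl (chlorine of 4 only; no atom of it remains in 5)
Why: Acid chloride formation followed by Friedel–Crafts acylation. The position ortho to bromine is para to one methoxy group and ortho to the other and is the site at which this arene is known to be formylated and acylated, whereas the position between the two methoxy groups is doubly flanked. No base is present, so the centre α to the acyl chloride should keep its configuration.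

Step 3
Reactants: 5 bromoaryl diketone
Product: 6 (1R,3S)-3-(2-bromo-4,6-dimethoxybenzoyl)-2,2-dimethylcyclobutane-1-carboxylic acid
Conditions: NaOBr (from Br2 and NaOH), dioxane/H2O, 0 °C; then HCl to pH 2
Reagents that add atoms: sodium hydroxide, [Na+].[OH-] (oxygen of the carboxyl OH)
Why: Haloform (Lieben) degradation, the classical way from pinonic-type methyl ketones to the acids with retention of the cis configuration. Only the methyl ketone can be trihalogenated; the aryl ketone has a single hindered tertiary α-hydrogen and is twisted between bromine and methoxy, and the acylated bromoarene is a poor partner for hypobromite in cold alkali.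

Step 4
Reactants: 6 keto acid
Product: 7 methyl (1R,3S)-3-(2-bromo-4,6-dimethoxybenzoyl)-2,2-dimethylcyclobutane-1-carboxylate
Conditions: TMSCHN2, toluene/MeOH, 0 °C to rt
Reagents that add atoms: trimethylsilyldiazomethane, C[Si](C)(C)C=[N+]=[N-]
Why: Methyl esterification with a diazoalkane under neutral conditions, chosen so that no base meets the epimerisable C–H next to the aryl ketone.

Step 5
Reactants: 7 bromoaryl keto ester
Product: 8 methyl (2R,2aR,7aS)-4,6-dimethoxy-1,1-dimethyl-7-oxo-2,2a,7,7a-tetrahydro-1H-cyclobuta[a]indene-2-carboxylate (endo ester)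
Conditions: Pd(OAc)2 (10 mol%), PCy3·HBF4 (20 mol%), CsOPiv (0.5 equiv), Cs2CO3 (1.5 equiv), mesitylene, 120 °C, argon
Reagents that add atoms: none
Why: Proposed new method: oxidative addition of zerovalent palladium into the C2b–Br bond, pivalate-assisted concerted metalation–deprotonation of the C2a–H that lies cis to the aroyl group, and C(sp2)–C(sp3) reductive elimination should forge C2b–C2a; the closest known reaction type is the palladium/pivalate intramolecular C(sp3)–H arylation of aryl bromides at methyl and cyclopropyl C–H bonds through six-membered palladacycles, and a cyclobutane CH2 is reasoned to follow the cyclopropane case because its C–H bonds are s-rich and comparatively acidic. Ring B closes as a five-membered ring by reductive elimination from the six-membered palladacycle Pd–C2b–C6a–C7–C7a–C2a. The one new stereocentre, C2a, is controlled by C7a: only the C2a–H on the face of the aroyl group can enter the palladacycle, so the fusion must be cis. Site selectivity is needed against the C7a–H (five-membered palladacycle leading to a strained four-membered ring) and the C1 methyl groups (seven-membered palladacycle), and palladacycle size secures it. The step also needs C7a to keep its configuration under carbonate at 120 °C; the ketone is twisted between bromine and methoxy and could enolise only to an alkylidenecyclobutane, which should be slow in a non-polar solvent. Any epimer that does form cyclises to the exo-ester diastereomer, which is removed by chromatography so that only the endo ester 8 is carried on. The ester is a spectator whose configuration is erased later at C2.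

Step 6
Reactants: 8 tricyclic keto ester
Product: 9 (2R,2aR,7aS)-4,6-dimethoxy-1,1-dimethyl-7-oxo-2,2a,7,7a-tetrahydro-1H-cyclobuta[a]indene-2-carboxylic acid
Conditions: LiOH·H2O, THF/MeOH/H2O, 40 °C; then 1 M HCl
Reagents that add atoms: lithium hydroxide, [Li+].[OH-] (oxygen of the carboxyl OH)
Why: Ester saponification. C7a cannot epimerise because the fusion must stay cis, and any epimerisation at C2 is immaterial since C2 becomes a radical in step 9.

Step 7
Reactants: 9 tricyclic keto acid
Product: 10 1,3-dioxoisoindolin-2-yl (2R,2aR,7aS)-4,6-dimethoxy-1,1-dimethyl-7-oxo-2,2a,7,7a-tetrahydro-1H-cyclobuta[a]indene-2-carboxylate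
Conditions: N-hydroxyphthalimide, DIC, DMAP (cat.), CH2Cl2, rt
Reagents that add atoms: N-hydroxyphthalimide, O=C1c2ccccc2C(=O)N1O
Why: Steglich-type carbodiimide esterification to the redox-active ester. No free hydroxyl is present to compete.

Step 8
Reactants: 11 4-bromobenzene-1,2-diol
Product: 12 4-bromo-1,2-bis[(tert-butyldimethylsilyl)oxy]benzene
Conditions: TBSCl (2.4 equiv), imidazole, DMF, rt
Reagents that add atoms: tert-butyldimethylsilyl chloride, CC(C)(C)[Si](C)(C)Cl
Why: Standard silylation of both phenols. The silyl ethers survive organolithium and organozinc chemistry and leave with fluoride at the end.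

Step 9
Reactants: 10 redox-active ester; 12 silylated bromocatechol
Product: 15 (2S,2aS,7aS)-2-{3,4-bis[(tert-butyldimethylsilyl)oxy]phenyl}-4,6-dimethoxy-1,1-dimethyl-1,2,2a,7a-tetrahydro-7H-cyclobuta[a]inden-7-one, via aryllithium 13 (not isolated), via arylzinc chloride 14 (not isolated)
Conditions: 12, n-BuLi, THF, −78 °C; ZnCl2, THF, −78 °C to rt; then 10, NiCl2(glyme) (20 mol%), 4,4′-di-tert-butyl-2,2′-bipyridine (40 mol%), THF/DMF, rt
Reagents that add atoms: n-butyllithium, [Li]CCCC (lithium of 13); zinc chloride, Cl[Zn]Cl (zinc and chlorine of 14); no atom of either remains in 15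
Why: Nickel-catalysed decarboxylative Negishi-type arylation of a secondary redox-active ester, known for cyclobutyl cases. Electron transfer and loss of CO2 give the C2 radical, which is captured by the aryl–nickel species on the convex face, away from ring B, so the aryl group ends exo whatever the configuration of the acid was. The lithium is not ortho to a silyloxy group, so no silyl migration is expected.

Step 10
Reactants: 15 aryl dimethoxy ketone
Product: 16 (2S,2aS,7aS)-2-{3,4-bis[(tert-butyldimethylsilyl)oxy]phenyl}-6-hydroxy-4-methoxy-1,1-dimethyl-1,2,2a,7a-tetrahydro-7H-cyclobuta[a]inden-7-one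
Conditions: MgI2·OEt2 (3 equiv), toluene, 80 °C; then 1 M HCl
Reagents that add atoms: none
Why: Chelation-controlled demethylation: magnesium bound between the C7 carbonyl and the C6 methoxy oxygen activates only that methyl group toward iodide. The C4 methoxy group and the silyl ethers are not chelated and should stay.

Step 11
Reactants: 16 chelated hydroxy ketone
Product: 18 (2S,2aR,7aS)-2-{3,4-bis[(tert-butyldimethylsilyl)oxy]phenyl}-4-methoxy-1,1-dimethyl-2,2a,7,7a-tetrahydro-1H-cyclobuta[a]inden-6-ol, via ethyl carbonate 17 (not isolated)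
Conditions: ClCO2Et, Et3N, THF, 0 °C; then NaBH4, H2O, 0 °C to rt
Reagents that add atoms: ethyl chloroformate, CCOC(=O)Cl (carbonate group of 17 only; no atom of it remains in 18)
Why: Known deoxygenation of ortho-hydroxyaryl ketones. Borohydride reduces the ketone, the carbonate moves to the benzylic oxygen, the phenoxide expels it to an ortho-quinone methide, and a second hydride adds at C7. No cation is formed next to the cyclobutane, so ring expansion is avoided.

Step 12
Reactants: 18 phenol
Product: 19 (2S,2aR,7aS)-3-bromo-2-{3,4-bis[(tert-butyldimethylsilyl)oxy]phenyl}-4-methoxy-1,1-dimethyl-2,2a,7,7a-tetrahydro-1H-cyclobuta[a]inden-6-ol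
Conditions: NBS (1.0 equiv), MeCN, −30 to 0 °C, dark
Reagents that add atoms: N-bromosuccinimide, BrN1C(=O)CCC1=O
Why: Electrophilic aromatic bromination. C3 is para to the free hydroxyl and ortho to the methoxy group, while C5 lies between two oxygen substituents, the site such 3-methoxyphenols avoid. The silylated catechol ring is far less activated than the free phenol.

Step 13
Reactants: 19 aryl bromide
Product: 20 (2S,2aR,7aS)-2-{3,4-bis[(tert-butyldimethylsilyl)oxy]phenyl}-4-methoxy-1,1-dimethyl-3-(3-methylbut-2-en-1-yl)-2,2a,7,7a-tetrahydro-1H-cyclobuta[a]inden-6-ol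
Conditions: tributyl(3-methylbut-2-en-1-yl)stannane (1.5 equiv), Pd(PPh3)4 (10 mol%), DMF, 100 °C, degassed
Reagents that add atoms: tributyl(3-methylbut-2-en-1-yl)stannane, CCCC[Sn](CCCC)(CCCC)CC=C(C)C
Why: Stille coupling with a prenylstannane, the established way to linear prenyl arenes. The free phenol and the silyl ethers are tolerated under these neutral conditions.

Step 14
Reactants: 20 bis-silyl ether
Product: 21 4-[(2S,2aR,7aS)-6-hydroxy-4-methoxy-1,1-dimethyl-3-(3-methylbut-2-en-1-yl)-2,2a,7,7a-tetrahydro-1H-cyclobuta[a]inden-2-yl]benzene-1,2-diol (CNP0236667.1)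
Conditions: TBAF (2.5 equiv), AcOH (3 equiv), THF, 0 °C, argon
Reagents that add atoms: none
Why: Fluoride desilylation of aryl silyl ethers. The acetic acid buffer and exclusion of air should keep the catecholate from oxidising, and nothing acidic enough to touch the prenyl group is present.

## Compound list

1 | (1S,5S)-(−)-verbenone, (1S,5S)-4,6,6-trimethylbicyclo[3.1.1]hept-3-en-2-one | C1[C@H](C(=O)C=C2C)C(C)(C)[C@@H]12 | starting material
2 | (1S,3R)-3-acetyl-2,2-dimethylcyclobutane-1-carboxylic acid (cis-pinononic acid) | C1[C@H](C(=O)O)C(C)(C)[C@@H]1C(C)=O | intermediate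
3 | 1-bromo-3,5-dimethoxybenzene | COc1cc(Br)cc(OC)c1 | starting material
4 | (1S,3R)-3-acetyl-2,2-dimethylcyclobutane-1-carbonyl chloride | C1[C@H](C(=O)Cl)C(C)(C)[C@@H]1C(C)=O | intermediate (not isolated)
5 | 1-[(1R,3S)-3-(2-bromo-4,6-dimethoxybenzoyl)-2,2-dimethylcyclobutyl]ethan-1-one | C1[C@H](C(=O)c2c(Br)cc(OC)cc2OC)C(C)(C)[C@@H]1C(C)=O | intermediate
6 | (1R,3S)-3-(2-bromo-4,6-dimethoxybenzoyl)-2,2-dimethylcyclobutane-1-carboxylic acid | C1[C@H](C(=O)c2c(Br)cc(OC)cc2OC)C(C)(C)[C@@H]1C(=O)O | intermediate
7 | methyl (1R,3S)-3-(2-bromo-4,6-dimethoxybenzoyl)-2,2-dimethylcyclobutane-1-carboxylate | C1[C@H](C(=O)c2c(Br)cc(OC)cc2OC)C(C)(C)[C@@H]1C(=O)OC | intermediate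
8 | methyl (2R,2aR,7aS)-4,6-dimethoxy-1,1-dimethyl-7-oxo-2,2a,7,7a-tetrahydro-1H-cyclobuta[a]indene-2-carboxylate | COc1cc(OC)c2c(c1)[C@@H]1[C@H](C2=O)C(C)(C)[C@@H]1C(=O)OC | intermediate
9 | (2R,2aR,7aS)-4,6-dimethoxy-1,1-dimethyl-7-oxo-2,2a,7,7a-tetrahydro-1H-cyclobuta[a]indene-2-carboxylic acid | COc1cc(OC)c2c(c1)[C@@H]1[C@H](C2=O)C(C)(C)[C@@H]1C(=O)O | intermediate
10 | 1,3-dioxoisoindolin-2-yl (2R,2aR,7aS)-4,6-dimethoxy-1,1-dimethyl-7-oxo-2,2a,7,7a-tetrahydro-1H-cyclobuta[a]indene-2-carboxylate | COc1cc(OC)c2c(c1)[C@@H]1[C@H](C2=O)C(C)(C)[C@@H]1C(=O)ON1C(=O)c2ccccc2C1=O | intermediate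
11 | 4-bromobenzene-1,2-diol | Oc1ccc(Br)cc1O | starting material
12 | 4-bromo-1,2-bis[(tert-butyldimethylsilyl)oxy]benzene | CC(C)(C)[Si](C)(C)Oc1ccc(Br)cc1O[Si](C)(C)C(C)(C)C | intermediate
13 | {3,4-bis[(tert-butyldimethylsilyl)oxy]phenyl}lithium | [Li]c1ccc(O[Si](C)(C)C(C)(C)C)c(O[Si](C)(C)C(C)(C)C)c1 | intermediate (not isolated)
14 | {3,4-bis[(tert-butyldimethylsilyl)oxy]phenyl}zinc chloride | Cl[Zn]c1ccc(O[Si](C)(C)C(C)(C)C)c(O[Si](C)(C)C(C)(C)C)c1 | intermediate (not isolated)
15 | (2S,2aS,7aS)-2-{3,4-bis[(tert-butyldimethylsilyl)oxy]phenyl}-4,6-dimethoxy-1,1-dimethyl-1,2,2a,7a-tetrahydro-7H-cyclobuta[a]inden-7-one | COc1cc(OC)c2c(c1)[C@@H]1[C@H](C2=O)C(C)(C)[C@H]1c1ccc(O[Si](C)(C)C(C)(C)C)c(O[Si](C)(C)C(C)(C)C)c1 | intermediate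
16 | (2S,2aS,7aS)-2-{3,4-bis[(tert-butyldimethylsilyl)oxy]phenyl}-6-hydroxy-4-methoxy-1,1-dimethyl-1,2,2a,7a-tetrahydro-7H-cyclobuta[a]inden-7-one | COc1cc(O)c2c(c1)[C@@H]1[C@H](C2=O)C(C)(C)[C@H]1c1ccc(O[Si](C)(C)C(C)(C)C)c(O[Si](C)(C)C(C)(C)C)c1 | intermediate
17 | (2S,2aS,7aS)-2-{3,4-bis[(tert-butyldimethylsilyl)oxy]phenyl}-4-methoxy-1,1-dimethyl-7-oxo-2,2a,7,7a-tetrahydro-1H-cyclobuta[a]inden-6-yl ethyl carbonate | COc1cc(OC(=O)OCC)c2c(c1)[C@@H]1[C@H](C2=O)C(C)(C)[C@H]1c1ccc(O[Si](C)(C)C(C)(C)C)c(O[Si](C)(C)C(C)(C)C)c1 | intermediate (not isolated)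
18 | (2S,2aR,7aS)-2-{3,4-bis[(tert-butyldimethylsilyl)oxy]phenyl}-4-methoxy-1,1-dimethyl-2,2a,7,7a-tetrahydro-1H-cyclobuta[a]inden-6-ol | COc1cc(O)c2c(c1)[C@@H]1[C@H](C2)C(C)(C)[C@H]1c1ccc(O[Si](C)(C)C(C)(C)C)c(O[Si](C)(C)C(C)(C)C)c1 | intermediate
19 | (2S,2aR,7aS)-3-bromo-2-{3,4-bis[(tert-butyldimethylsilyl)oxy]phenyl}-4-methoxy-1,1-dimethyl-2,2a,7,7a-tetrahydro-1H-cyclobuta[a]inden-6-ol | COc1cc(O)c2c(c1Br)[C@@H]1[C@H](C2)C(C)(C)[C@H]1c1ccc(O[Si](C)(C)C(C)(C)C)c(O[Si](C)(C)C(C)(C)C)c1 | intermediate
20 | (2S,2aR,7aS)-2-{3,4-bis[(tert-butyldimethylsilyl)oxy]phenyl}-4-methoxy-1,1-dimethyl-3-(3-methylbut-2-en-1-yl)-2,2a,7,7a-tetrahydro-1H-cyclobuta[a]inden-6-ol | COc1cc(O)c2c(c1CC=C(C)C)[C@@H]1[C@H](C2)C(C)(C)[C@H]1c1ccc(O[Si](C)(C)C(C)(C)C)c(O[Si](C)(C)C(C)(C)C)c1 | intermediate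
21 | 4-[(2S,2aR,7aS)-6-hydroxy-4-methoxy-1,1-dimethyl-3-(3-methylbut-2-en-1-yl)-2,2a,7,7a-tetrahydro-1H-cyclobuta[a]inden-2-yl]benzene-1,2-diol | COc1cc(O)c2c(c1CC=C(C)C)[C@@H]1[C@H](C2)C(C)(C)[C@H]1c1ccc(O)c(O)c1 | target

## Step count and least certain steps

Total: 14 steps. Longest linear sequence: 13 steps (steps 1–7 and 9–14 from verbenone); step 8 is a one-step branch.

**Step 5 (key step, proposed new method).**
- **What may go wrong:** C–H cleavage at the cyclobutane CH2 may be slower than at the methyl and cyclopropyl C–H bonds for which this catalysis is established. Protodebromination, activation of a C1 methyl group through the larger palladacycle, or epimerisation at C7a before cyclisation could then take over.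
- **Fallback (known chemistry), from 2 to 9:** Acid chloride 4, made from 2 as in step 2, is trapped with 8-aminoquinoline and Et3N to give (1S,3R)-3-acetyl-2,2-dimethyl-N-(quinolin-8-yl)cyclobutane-1-carboxamide F1. Aminoquinoline-directed C–H arylation with divalent palladium (Pd(OAc)2, AgOAc, 1-iodo-3,5-dimethoxybenzene, tert-amyl alcohol, 110 °C), a reaction known on gem-dimethylcyclobutane carboxamides, places the aryl group on the ring CH2 cis to the amide and gives (1S,3R,4S)-3-acetyl-4-(3,5-dimethoxyphenyl)-2,2-dimethyl-N-(quinolin-8-yl)cyclobutane-1-carboxamide F2. Boc2O and DMAP give tert-butyl N-[(1S,3R,4S)-3-acetyl-4-(3,5-dimethoxyphenyl)-2,2-dimethylcyclobutane-1-carbonyl]-N-(quinolin-8-yl)carbamate F3, which LiOH/H2O2 cleaves to (1S,3R,4S)-3-acetyl-4-(3,5-dimethoxyphenyl)-2,2-dimethylcyclobutane-1-carboxylic acid F4. TFAA-promoted intramolecular Friedel–Crafts acylation, possible only for the cis acid, closes ring B to (2R,2aS,7aS)-2-acetyl-4,6-dimethoxy-1,1-dimethyl-1,2,2a,7a-tetrahydro-7H-cyclobuta[a]inden-7-one F5, and haloform degradation as in step 3 gives 9. The detour is longer, but the cis delivery of the aryl group and the ring closure fix C2a in the same sense.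

**Step 3 (haloform degradation).**
- **What may go wrong:** Ring bromination of the dimethoxyarene by hypobromite, or halogenation and epimerisation at the C–H next to the aryl ketone, which would feed the wrong trans series.
- **Fallback, from 5 to 6:** Ortoleva–King reaction. Heating 5 with I2 in pyridine gives 1-{2-[(1R,3S)-3-(2-bromo-4,6-dimethoxybenzoyl)-2,2-dimethylcyclobutyl]-2-oxoethyl}pyridin-1-ium iodide F6, which aqueous NaOH cleaves to 6 without any free hypohalite.

**Step 9 (decarboxylative arylation).**
- **What may go wrong:** Addition of the arylzinc to the activated ester carbonyl, or reduction or ring opening of the C2 radical before the nickel species captures it at this neopentyl-type position. Facial selectivity could also be lower than expected.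
- **Fallback, from 9 to 15:** Iododecarboxylation of 9 (PhI(OAc)2, I2, visible light, CH2Cl2) gives (2S,2aS,7aS)-2-iodo-4,6-dimethoxy-1,1-dimethyl-1,2,2a,7a-tetrahydro-7H-cyclobuta[a]inden-7-one F7, drawn as the exo iodide although its C2 configuration does not matter. Nickel-catalysed cross-electrophile coupling of this iodide with aryl bromide 12 (NiBr2(glyme), 4,4′-di-tert-butyl-2,2′-bipyridine, Zn, NaI, DMA, 60 °C) gives 15 with neither an organozinc reagent nor an activated ester.

**Step 11 (deoxygenation at C7).**
- **What may go wrong:** Reduction stopping at the benzylic alcohol if carbonate transfer and elimination are slow in the rigid five-membered ring, or loss of the aryl silyl ethers in basic aqueous borohydride.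
- **Fallback, from 16 to 18:** NaBH4 in THF/MeOH reduces 16 from the convex face to (2S,2aS,7R,7aS)-2-{3,4-bis[(tert-butyldimethylsilyl)oxy]phenyl}-4-methoxy-1,1-dimethyl-2,2a,7,7a-tetrahydro-1H-cyclobuta[a]indene-6,7-diol F8, and hydrogenolysis of this electron-rich benzylic alcohol (H2, Pd/C, EtOAc/AcOH) gives 18. No alkene or halide is present at this stage.

**Step 13 (prenylation).**
- **What may go wrong:** Slow oxidative addition at a bromide flanked by the methoxy group and the ring fusion, protodebromination, or allyl transposition giving the 1,1-dimethylallyl isomer.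
- **Fallback, from 19 to 20:** Stille allylation with allyltributylstannane (Pd(PPh3)4, DMF) has no regiochemical ambiguity and gives (2S,2aR,7aS)-2-{3,4-bis[(tert-butyldimethylsilyl)oxy]phenyl}-4-methoxy-1,1-dimethyl-3-(prop-2-en-1-yl)-2,2a,7,7a-tetrahydro-1H-cyclobuta[a]inden-6-ol F9, and cross-metathesis with 2-methyl-2-butene (second-generation Grubbs catalyst, CH2Cl2, 40 °C) gives 20.

## Further compounds

F1 | step 5 | (1S,3R)-3-acetyl-2,2-dimethyl-N-(quinolin-8-yl)cyclobutane-1-carboxamide | C1[C@H](C(=O)Nc2cccc3cccnc23)C(C)(C)[C@@H]1C(C)=O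
F2 | step 5 | (1S,3R,4S)-3-acetyl-4-(3,5-dimethoxyphenyl)-2,2-dimethyl-N-(quinolin-8-yl)cyclobutane-1-carboxamide | COc1cc(OC)cc(c1)[C@@H]1[C@H](C(=O)Nc2cccc3cccnc23)C(C)(C)[C@@H]1C(C)=O
F3 | step 5 | tert-butyl N-[(1S,3R,4S)-3-acetyl-4-(3,5-dimethoxyphenyl)-2,2-dimethylcyclobutane-1-carbonyl]-N-(quinolin-8-yl)carbamate | COc1cc(OC)cc(c1)[C@@H]1[C@H](C(=O)N(C(=O)OC(C)(C)C)c2cccc3cccnc23)C(C)(C)[C@@H]1C(C)=O
F4 | step 5 | (1S,3R,4S)-3-acetyl-4-(3,5-dimethoxyphenyl)-2,2-dimethylcyclobutane-1-carboxylic acid | COc1cc(OC)cc(c1)[C@@H]1[C@H](C(=O)O)C(C)(C)[C@@H]1C(C)=O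
F5 | step 5 | (2R,2aS,7aS)-2-acetyl-4,6-dimethoxy-1,1-dimethyl-1,2,2a,7a-tetrahydro-7H-cyclobuta[a]inden-7-one | COc1cc(OC)c2c(c1)[C@@H]1[C@H](C2=O)C(C)(C)[C@@H]1C(C)=O
F6 | step 3 | 1-{2-[(1R,3S)-3-(2-bromo-4,6-dimethoxybenzoyl)-2,2-dimethylcyclobutyl]-2-oxoethyl}pyridin-1-ium iodide | C1[C@H](C(=O)c2c(Br)cc(OC)cc2OC)C(C)(C)[C@@H]1C(=O)C[n+]1ccccc1.[I-]
F7 | step 9 | (2S,2aS,7aS)-2-iodo-4,6-dimethoxy-1,1-dimethyl-1,2,2a,7a-tetrahydro-7H-cyclobuta[a]inden-7-one | COc1cc(OC)c2c(c1)[C@@H]1[C@H](C2=O)C(C)(C)[C@H]1I
F8 | step 11 | (2S,2aS,7R,7aS)-2-{3,4-bis[(tert-butyldimethylsilyl)oxy]phenyl}-4-methoxy-1,1-dimethyl-2,2a,7,7a-tetrahydro-1H-cyclobuta[a]indene-6,7-diol | COc1cc(O)c2c(c1)[C@@H]1[C@H]([C@H]2O)C(C)(C)[C@H]1c1ccc(O[Si](C)(C)C(C)(C)C)c(O[Si](C)(C)C(C)(C)C)c1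
F9 | step 13 | (2S,2aR,7aS)-2-{3,4-bis[(tert-butyldimethylsilyl)oxy]phenyl}-4-methoxy-1,1-dimethyl-3-(prop-2-en-1-yl)-2,2a,7,7a-tetrahydro-1H-cyclobuta[a]inden-6-ol | COc1cc(O)c2c(c1CC=C)[C@@H]1[C@H](C2)C(C)(C)[C@H]1c1ccc(O[Si](C)(C)C(C)(C)C)c(O[Si](C)(C)C(C)(C)C)c1
A1 | alternative 1 | 4-bromo-5-methoxy-7-[(triisopropylsilyl)oxy]-1H-indene | COc1cc(O[Si](C(C)C)(C(C)C)C(C)C)c2c(c1Br)C=CC2
A2 | alternative 1 | 2-{3,4-bis[(tert-butyldimethylsilyl)oxy]phenyl}-1-(trans-2,5-dimethylpyrrolidin-1-yl)ethan-1-one (one enantiomer; the SMILES of A2 and A3 omit the configuration of the auxiliary) | O=C(Cc1ccc(O[Si](C)(C)C(C)(C)C)c(O[Si](C)(C)C(C)(C)C)c1)N1C(C)CCC1C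
A3 | alternative 1 | trans-1-(2-{3,4-bis[(tert-butyldimethylsilyl)oxy]phenyl}ethenylidene)-2,5-dimethylpyrrolidin-1-ium trifluoromethanesulfonate | C(=C=[N+]1C(C)CCC1C)c1ccc(O[Si](C)(C)C(C)(C)C)c(O[Si](C)(C)C(C)(C)C)c1.[O-]S(=O)(=O)C(F)(F)F
A4 | alternative 1 | 2-{3,4-bis[(tert-butyldimethylsilyl)oxy]phenyl}-3-bromo-4-methoxy-6-[(triisopropylsilyl)oxy]-2,2a,7,7a-tetrahydro-1H-cyclobuta[a]inden-1-one (ring stereocentres as in the target) | COc1cc(O[Si](C(C)C)(C(C)C)C(C)C)c2c(c1Br)[C@@H]1[C@H](C2)C(=O)[C@H]1c1ccc(O[Si](C)(C)C(C)(C)C)c(O[Si](C)(C)C(C)(C)C)c1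
A5 | alternative 2 | dimethyl 3-[3,4-bis(methoxymethoxy)phenyl]-4,4-dimethylcyclobutane-1,2-dicarboxylate (cis diester, stereocentres as in the target) | COC(=O)[C@@H]1[C@H](C(=O)OC)C(C)(C)[C@H]1c1ccc(OCOC)c(OCOC)c1
A6 | alternative 2 | pentane-2,4-dione | CC(=O)CC(C)=O
A7 | alternative 2 | 2-[3,4-bis(methoxymethoxy)phenyl]-4,6-dihydroxy-1,1-dimethyl-1,2,2a,7a-tetrahydro-7H-cyclobuta[a]inden-7-one (ring stereocentres as in the target) | Oc1cc(O)c2c(c1)[C@@H]1[C@H](C2=O)C(C)(C)[C@H]1c1ccc(OCOC)c(OCOC)c1
A8 | alternative 3 | 2-diazo-1-{7-[3,4-bis(tert-butyldimethylsilyloxy)phenyl]-6,6-dimethylbicyclo[3.2.0]hept-2-en-2-yl}ethan-1-one (ring stereocentres as in the target) | C1=C(C(=O)C=[N+]=[N-])[C@@H]2[C@H](C1)C(C)(C)[C@H]2c1ccc(O[Si](C)(C)C(C)(C)C)c(O[Si](C)(C)C(C)(C)C)c1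
A9 | alternative 3 | methoxyethyne | COC#C
A10 | alternative 3 | (2S,2aR,7aS)-2-{3,4-bis[(tert-butyldimethylsilyl)oxy]phenyl}-4-methoxy-1,1-dimethyl-2,2a,7,7a-tetrahydro-1H-cyclobuta[a]inden-6-ol (identical with 18) | COc1cc(O)c2c(c1)[C@@H]1[C@H](C2)C(C)(C)[C@H]1c1ccc(O[Si](C)(C)C(C)(C)C)c(O[Si](C)(C)C(C)(C)C)c1
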